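**Assumption:** furan-3(2H)-one is available commercially. The two guaiacyl units enter as O-benzyl-protected reagents, 4-(benzyloxy)-3-methoxyphenylboronic acid and 4-(benzyloxy)-3-methoxybenzaldehyde.

## Retrosynthetic overview
1. Target 8 is an all-cis 2,3,4-trisubstituted THF. Its C4–OH comes from hydride reduction of the THF-3-one (6 → 7) from the face anti to the two cis substituents.
2. Ketone 6 comes from hydroxyl-directed syn-hydrogenation of the C4=C5 bond of carbinol 5. The carbinol stereocentre sets C2 and C3 cis.
3. Carbinol 5 comes from asymmetric transfer hydrogenation of aroyl ketone 4.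
4. Key bond: the C5–C(=O)Ar′ bond of 4 is formed by aroyl-radical C–H acylation of 4-aryl-3(2H)-furanone 3. Compound 3 comes from Suzuki coupling of bromide 2, which comes from furan-3(2H)-one 1.
5. No ring is constructed; the only ring is in 1, and every stereocentre is set by a reduction step.

## Route

**Step 1**
Reactants: 1, furan-3(2H)-one
Product: 2, 4-bromofuran-3(2H)-one
Conditions: NBS, CH2Cl2, 0 °C
Reagents that add atoms: N-bromosuccinimide, O=C1CCC(=O)N1Br (adds Br)
Why: C4 is the nucleophilic α-carbon of the vinylogous ester, so electrophilic α-bromination is regioselective; no stereocentre forms.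

**Step 2**
Reactants: 2
Product: 3, 4-[4-(benzyloxy)-3-methoxyphenyl]furan-3(2H)-one
Conditions: Pd(PPh3)4 (5 mol %), K2CO3, dioxane/H2O 4:1, 70 °C
Reagents that add atoms: 4-(benzyloxy)-3-methoxyphenylboronic acid, COc1cc(B(O)O)ccc1OCc1ccccc1 (adds the aryl group)
Why: Suzuki–Miyaura coupling of a vinyl bromide; no stereocentre forms.

**Step 3 (key radical step)**
Reactants: 3
Product: 4, 5-[4-(benzyloxy)-3-methoxybenzoyl]-4-[4-(benzyloxy)-3-methoxyphenyl]furan-3(2H)-one
Conditions: Ar′CHO (3 equiv), TBADT (2 mol %), Na2S2O8 (2 equiv), MeCN/H2O 9:1, 390 nm, 25 °C, N2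
Reagents that add atoms: 4-(benzyloxy)-3-methoxybenzaldehyde, COc1cc(C=O)ccc1OCc1ccccc1 (adds the aroyl group)
Why: Proposed new method: decatungstate photo-HAT turns the aldehyde into a nucleophilic aroyl radical that adds to the electrophilic β-carbon C5 of the push–pull enone, giving a tertiary benzylic α-keto radical that persulfate oxidises and that loses H⁺ to restore the C4=C5 bond; the closest known reaction types are TBADT hydroacylation of Michael acceptors and oxidative (Minisci-type) acylation of chromones and quinones, and no stereocentre is made here.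

**Step 4**
Reactants: 4
Product: 5, (R)-5-{[4-(benzyloxy)-3-methoxyphenyl](hydroxy)methyl}-4-[4-(benzyloxy)-3-methoxyphenyl]furan-3(2H)-one
Conditions: RuCl[(S,S)-TsDPEN](p-cymene) (2 mol %), HCO2H/Et3N 5:2, CH2Cl2, 30 °C
Reagents that add atoms: none
Why: Noyori–Ikariya asymmetric transfer hydrogenation of the aroyl ketone, which is more electrophilic than the vinylogous-ester C=O and is reduced selectively; the catalyst enantiomer sets the (R)-carbinol, the only stereocentre installed independently.

**Step 5**
Reactants: 5
Product: 6, (4S,5S)-5-[(R)-(4-benzyloxy-3-methoxyphenyl)(hydroxy)methyl]-4-[4-(benzyloxy)-3-methoxyphenyl]dihydrofuran-3(2H)-one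
Conditions: [Ir(cod)(PCy3)(py)]PF6 (10 mol %), H2 (30 bar), CH2Cl2, 25 °C
Reagents that add atoms: none (H2 adds only hydrogen)
Why: Crabtree-type hydroxyl-directed syn-hydrogenation delivers both H atoms to C4=C5 from the face syn to the carbinol OH, with the carbinol in its A(1,3)-minimised rotamer (C–H in plane toward the C4-aryl); this places H on the bottom face at C2 and C3 so that the carbinol and aryl groups are cis (2,3-cis) and sets both ring stereocentres from the (R)-carbinol.

**Step 6**
Reactants: 6
Product: 7, (3S,4R,5S)-5-[(R)-(4-benzyloxy-3-methoxyphenyl)(hydroxy)methyl]-4-[4-(benzyloxy)-3-methoxyphenyl]oxolan-3-ol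
Conditions: L-Selectride, THF, −78 °C
Reagents that add atoms: none (adds only hydride)
Why: Bulky hydride attacks the ketone from the convex face anti to the cis aryl and carbinol substituents, so the new OH is cis to both (all-cis) in a sterically controlled reduction.

**Step 7**
Reactants: 7
Product: 8, target
Conditions: H2 (1 atm), 10 % Pd/C, EtOAc/MeOH 1:1, 25 °C, 3 h
Reagents that add atoms: none (the benzyl groups leave as toluene)
Why: Hydrogenolysis removes the two aryl O-benzyl ethers; no stereocentre is touched.

## Compound list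
1 | furan-3(2H)-one | O=C1COC=C1 | starting material
2 | 4-bromofuran-3(2H)-one | O=C1COC=C1Br | intermediate
3 | 4-[4-(benzyloxy)-3-methoxyphenyl]furan-3(2H)-one | O=C1COC=C1c1ccc(OCc2ccccc2)c(OC)c1 | intermediate
4 | 5-[4-(benzyloxy)-3-methoxybenzoyl]-4-[4-(benzyloxy)-3-methoxyphenyl]furan-3(2H)-one | O=C1COC(C(=O)c2ccc(OCc3ccccc3)c(OC)c2)=C1c1ccc(OCc2ccccc2)c(OC)c1 | intermediate
5 | (R)-5-{[4-(benzyloxy)-3-methoxyphenyl](hydroxy)methyl}-4-[4-(benzyloxy)-3-methoxyphenyl]furan-3(2H)-one | O=C1COC([C@H](O)c2ccc(OCc3ccccc3)c(OC)c2)=C1c1ccc(OCc2ccccc2)c(OC)c1 | intermediate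
6 | (4S,5S)-5-[(R)-hydroxy(aryl)methyl]-4-aryl-dihydrofuran-3(2H)-one, bis-O-benzyl, 4,5-cis | COc1cc([C@H]2[C@@H]([C@H](O)c3ccc(OCc4ccccc4)c(OC)c3)OCC2=O)ccc1OCc1ccccc1 | intermediate
7 | (3S,4R,5S)-5-[(R)-hydroxy(aryl)methyl]-4-aryl-oxolan-3-ol, bis-O-benzyl, all-cis | COc1cc([C@H]2[C@@H]([C@H](O)c3ccc(OCc4ccccc4)c(OC)c3)OC[C@H]2O)ccc1OCc1ccccc1 | intermediate
8 | target | COc1cc([C@H]2[C@@H]([C@H](O)c3ccc(O)c(OC)c3)OC[C@H]2O)ccc1O | target

## Totals
Total steps: 7. Longest linear sequence: 7 (1 → 2 → 3 → 4 → 5 → 6 → 7 → 8).

## Three steps most likely to fail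
1. **Step 3, radical acylation.** The regiochemistry, the competing HAT at the furanone C2–H2, or over-oxidation may be a problem.
2. **Step 5, hydrogenation.** The tetrasubstituted enone may be sluggish or suffer C–O hydrogenolysis, and the α-aryl ketone product may epimerise at C3.
   Fallback: reverse the order. Reduce the C3 ketone of 5 with L-Selectride, protect it as the TBS ether, hydrogenate the enol ether with Pd/C from the face anti to the OTBS group (all-cis), then remove the silyl group.
3. **Step 1, bromination.** Parent furan-3(2H)-one can tautomerise to 3-hydroxyfuran and over-brominate or polymerise.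
   Fallback: build 3 directly. Condense 1-aryl-3-hydroxypropan-2-one with DMF-DMA to give the enaminone, then cyclise with acid to the 4-aryl-furanone.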